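The spring run ended with left-handed substrate left over. At 12.0 min left-handed product read 20 % of the 50.0 % its charge could give, and with 3 % of right-handed product the total stood near the 25.0 % its reagent allowed at one reagent per product. So I took reagent as the limiting reagent there.

- spring: left-handed substrate 0.015 M; right-handed substrate 0.015 M; reagent 0.0075 M; precatalyst 30 µM; added ligand 39 µM; run made earlier
- flask: left-handed substrate 0.015 M; reagent 0.0150 M; precatalyst 30 µM; added ligand 39 µM; right-handed substrate 0.015 M; time 40 min

spring run (percent of the left-handed substrate and right-handed substrate together charged)

| time / min | left-handed product / % | right-handed product / % |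
|---|---|---|
| 0.667 | 1 | 1 |
| 2.00 | 6 | 2 |
| 3.00 | 10 | 3 |
| 5.00 | 12 | 3 |
| 8.00 | 21 | 0 |
| 10.0 | 20 | 1 |
| 12.0 | 20 | 3 |

(standard deviation of a reading: 1.5 percentage points)

- free catalyst is single-handed; left-handed substrate and right-handed substrate are mirror images of each other, charged as a racemate, each of them at the stated concentration
- an excess is the difference of the two amounts in percent of their sum
- an excess is below zero if the other one leads

1. excess of left-handed product over right-handed product in the product at 2.0 min
2. excess of left-handed product over right-handed product in the product at 40 min
3. part of the left-handed substrate and right-handed substrate charged together that has reacted at 40 min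

In the flask the reagent charge over the left-handed substrate charge was 1.00, the equivalents of reagent per left-handed substrate, where reagent and the favoured substrate are matched. I tried two imagined catalysts on it. One that took left-handed substrate and nothing else gave excess 100 %; one blind to hand gave excess zero. Both gave conversion 50.0 %.

The last three spring readings put left-handed to right-handed product at 15.3, which I used as a rough selectivity factor s, since those right-handed readings sit close to their scatter of 1.5 percentage points. Early, with both substrates nearly whole, that ratio gave excess 87.7 %. Late, if the left-handed substrate keeps a fraction x, the right-handed substrate loses about −ln x / s of itself, and at these equivalents that loss equals x. Solving that by repeated substitution gave x near 13.3 % and a final excess near 73.4 %, with conversion 50.0 % once the reagent is used up.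

The forecast said 52 %, 80 % and 45 %, seeing "a poorly selective early phase", so its early excess stood below mine; its final excess stood above mine.

The flask gave 87.0 %, 76.1 % and 48.4 %.

    precatalyst → free catalyst (k = 0.0907 min⁻¹)
    reagent + free catalyst + right-handed substrate → free catalyst + right-handed product (k = 1.68 × 10⁵ M⁻² min⁻¹)
    free catalyst + added ligand ⇌ idle complex (K = 46000 M⁻¹, k = 2440 M⁻¹ min⁻¹)
    2 free catalyst → spent catalyst (k = 4460 M⁻¹ min⁻¹)
    reagent + free catalyst + left-handed substrate → free catalyst + left-handed product (k = 43500 M⁻² s⁻¹)

The early excess lay 35 points above the forecast. At 1.00 equivalents the flask kept, after 40.0 min, 3.3 % of its reagent and 15 % of its left-handed substrate, but 88 % of its right-handed substrate. The neighbouring flask with 0.060 M of reagent stood at 4.00 equivalents. There the left-handed substrate stood at 0 % after 40.0 min and 55 % of the reagent remained, so left-handed substrate ran out first. Conversion reached 90.5 %, right-handed product 40.5 %, and the excess fell to 10.5 %.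

(The readings come from a simulation for substances that don't exist, noise included.)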